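**Retrosynthetic overview**
1. Target 32 ⇐ late unveiling of the C14 enal from a PMB ether; the C9 acetate and the C8 (S)-2-acetoxy-2-methylbutanoate go onto a silyl-differentiated diol; C13 comes from a Mannich/elimination sequence on the γ-lactone.
2. Feature used: in the ten-membered carbocycle C1–C10, C8 and C9 carry an anti (8S,9R) pair of oxygens and the C9 carbinol sits next to the C1=C10 alkene that bears C14. An oxygen-bearing allyl nucleophile spanning C9–C10–C1 and a C8 carbonyl leave exactly this array, so the ring is opened at C8–C9.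
3. Seco-dialdehyde (C9 enal, C8 aldehyde on the trans γ-lactone O–C6–C7–C11–C12) ⇐ Evans syn-aldol of a succinate imide with the C6 (Z)-enal, then lactonisation.
4. C6 enal ⇐ neryl acetate: cleavage of the terminal alkene to the C1 aldehyde, Knoevenagel condensation with dimethyl malonate and reduction put C9 and C14 on C10.
5. Ring order: γ-lactone first (step 8), ten-membered carbocycle second (step 12).

Key step: step 12

Remark: positions are numbered as in germacranolides (ring C1–C10, lactone carbons C11–C13 with the ring oxygen on C6, C14 on C10, C15 on C4).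
Remark: step 9 cannot tell apart the two hydroxymethyl groups on C10, so 15, 16 and 17 are carried as both C1=C10 geometric isomers (the one with C9 trans to C2 is drawn); the allylchromium of step 12 no longer holds that geometry, so both converge.

Step 1
Reactants: 1 neryl acetate
Product: 3 (Z)-3-methyl-6-oxohex-2-en-1-yl acetate (C1 aldehyde), via epoxide 2 (not isolated)
Conditions: mCPBA, NaHCO3, CH2Cl2, 0 °C; then H5IO6, THF/Et2O, 0 °C
Reagents that add atoms: 3-chloroperoxybenzoic acid (mCPBA), O=C(OO)c1cccc(Cl)c1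
Why: Prilezhaev epoxidation takes the electron-rich terminal alkene rather than the one deactivated by the allylic acetate, and periodic acid opens the epoxide and cleaves the glycol (Malaprade cleavage) to the C1 aldehyde with loss of acetone.

Step 2
Reactants: 3 (Z)-3-methyl-6-oxohex-2-en-1-yl acetate; 4 dimethyl malonate
Product: 5 dimethyl 2-[(Z)-6-acetoxy-4-methylhex-4-en-1-ylidene]malonate
Conditions: piperidine (cat.), AcOH (cat.), PhH, reflux, Dean–Stark
Reagents that add atoms: none
Why: Knoevenagel condensation of the unbranched aldehyde with the active methylene compound installs C10 with two equal ester arms (future C9 and C14), so no C1=C10 geometry has to be controlled here.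

Step 3
Reactants: 5 dimethyl 2-[(Z)-6-acetoxy-4-methylhex-4-en-1-ylidene]malonate
Product: 6 (Z)-2-(6-hydroxy-4-methylhex-4-en-1-ylidene)propane-1,3-diol (C6/C9/C14 triol)
Conditions: i-Bu2AlH (excess), CH2Cl2, −78 → 0 °C; aq. KNaC4H4O6
Reagents that add atoms: none
Why: i-Bu2AlH reduces the two conjugated esters by 1,2-addition to allylic alcohols and cleaves the acetate in the same operation (hydride reduction of esters).

Step 4
Reactants: 6 triol
Product: 7 (Z)-6-(2,2-dimethyl-1,3-dioxan-5-ylidene)-3-methylhex-2-en-1-ol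
Conditions: Me2C(OMe)2, PPTS (cat.), CH2Cl2, 0 °C → rt
Reagents that add atoms: 2,2-dimethoxypropane, COC(C)(C)OC
Why: acid-catalysed transketalisation closes the six-membered isopropylidene acetal on the 1,3-diol only, which leaves the lone C6 hydroxyl free and keeps the two arms on C10 equivalent.

Step 5
Reactants: 7 acetonide alcohol
Product: 8 (Z)-6-(2,2-dimethyl-1,3-dioxan-5-ylidene)-3-methylhex-2-enal (C6 aldehyde)
Conditions: MnO2, CH2Cl2, rt
Reagents that add atoms: none
Why: MnO2 oxidises the allylic alcohol to the enal under neutral conditions that should keep the Z geometry of C4=C5 (allylic oxidation).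

Step 6
Reactants: 9 (S)-4-benzyl-2-oxazolidinone; 10 methyl 4-chloro-4-oxobutanoate
Product: 11 methyl 4-[(S)-4-benzyl-2-oxooxazolidin-3-yl]-4-oxobutanoate
Conditions: n-BuLi, THF, −78 °C; then 10, −78 → 0 °C
Reagents that add atoms: none
Why: N-acylation of the lithiated oxazolidinone by the acid chloride, which is far more electrophilic than the methyl ester.

Step 7
Reactants: 11 succinate imide; 8 C6 aldehyde
Product: 13 syn-aldol adduct (6R,7S), via boron enolate 12 (not isolated)
Conditions: Bu2BOTf, i-Pr2NEt, CH2Cl2, −78 → 0 °C; 8, −78 → 0 °C; pH 7 buffer, MeOH, H2O2, 0 °C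
Reagents that add atoms: none
Why: Evans syn-aldol, in which the Z boron enolate of the imide (the imide α-CH2 is enolised, not the ester) adds through a Zimmerman–Traxler chair on the face away from the benzyl group and so sets C7 (S) and C6 (R) together.

Step 8
Reactants: 13 syn-aldol adduct
Product: 14 trans-γ-lactone imide diol (6R,7S)
Conditions: PPTS, MeOH, 45 °C
Reagents that add atoms: none
Why: mild acid methanolysis removes the isopropylidene acetal and the C6 hydroxyl closes the γ-lactone onto the methyl ester (5-exo-trig transesterification); the syn-aldol relationship makes the C5 and C8 branches trans on the lactone and no stereocentre is touched.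

Step 9
Reactants: 14 lactone imide diol
Product: 15 mono-PMB ether (C14 OPMB and C9 OH)
Conditions: Ag2O, PMBCl, CH2Cl2, rt, dark
Reagents that add atoms: 4-methoxybenzyl chloride, COc1ccc(CCl)cc1
Why: Ag2O-mediated Williamson etherification of a symmetrical diol should stop at the monoether under neutral conditions that spare imide and lactone; either hydroxymethyl may react, which only decides the C1=C10 geometry.

Step 10
Reactants: 15 mono-PMB ether
Product: 16 lactone diol (C8 and C9 primary alcohols)
Conditions: NaBH4, THF/H2O, 0 °C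
Reagents that add atoms: none
Why: reductive cleavage of the N-acyl oxazolidinone, whose exocyclic carbonyl is more electrophilic than the lactone, gives the C8 alcohol and returns the auxiliary without touching C7.

Step 11
Reactants: 16 lactone diol
Product: 17 seco-dialdehyde (C9 enal and C8 aldehyde on the trans-lactone)
Conditions: Dess–Martin periodinane, NaHCO3, CH2Cl2, 0 °C → rt
Reagents that add atoms: none
Why: Dess–Martin oxidation converts both primary alcohols in one operation under buffered, non-basic conditions, which should avoid epimerisation at C7 and β-elimination of the lactone oxygen; the product is used at once.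

Step 12
Reactants: 17 seco-dialdehyde
Product: 19 ten-membered lactone (C8 OH; C9 OSiEt3; C14 OPMB; 8S,9R), via allylchromium 18 (not isolated)
Conditions: CrCl2 (8 equiv), Et3SiCl (2 equiv), DMF/THF, 25 °C, 17 added by syringe pump over 12 h (final 2 mM); pH 7 buffer
Reagents that add atoms: chlorotriethylsilane, CC[Si](CC)(CC)Cl
Why: Proposed new method: CrCl2 transfers two electrons to the C9 enal while Et3SiCl silylates its oxygen, which gives the (E)-γ-triethylsilyloxyallylchromium 18 (trivalent chromium on C1, the same species from either enal isomer), and this adds through C9 to the C8 aldehyde in a six-membered chair so that C8–C9 forms and the double bond returns to C1=C10. The closest known reactions are the intermolecular chromium-mediated cross-pinacol-type coupling of enals with aldehydes through γ-silyloxyallylchromium species and chromium allylation macrocyclisations. The ten-membered ring closes by intramolecular γ-allylation: C1 and C8 are 1,4-related in the chair and are bridged by the six-atom chain C2–C7, which requires one axial and one equatorial attachment. With C2 axial on C1 (an equatorial C2 would suffer allylic strain with the C14 CH2OPMB group) and C7 equatorial on C8, the E enol ether places the silyloxy group equatorial, which gives the erythro C8/C9 pair and the ring-cis C1=C10 alkene together. C7 controls the absolute sense: the bridge holds C6 anti to H8, and C9 should then approach anti to the C7–C11 bond, between H7 and C6 (a Felkin–Anh arrangement), and not between C6 and C11, which leads to 8S,9R. The step needs reduction of the enal in preference to the saturated aldehyde (only the conjugated carbonyl is reduced by CrCl2 under silyl activation), ring closure in preference to oligomerisation (syringe-pump addition at high dilution) and the face selectivity at C8, which is the least secure of the three.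

Step 13
Reactants: 19 ten-membered lactone
Product: 20 C8 TBS ether
Conditions: TBSOTf, 2,6-lutidine, CH2Cl2, −78 → 0 °C
Reagents that add atoms: tert-butyldimethylsilyl triflate, CC(C)(C)[Si](C)(C)OS(=O)(=O)C(F)(F)F
Why: silylation of the hindered C8 alcohol with a silyl triflate and a weak base protects it for the enolate chemistry without letting it attack the lactone carbonyl (silyl ether formation).

Step 14
Reactants: 20 C8 TBS ether
Product: 23 α-methylene lactone, via Mannich base 21 (not isolated), via methiodide 22 (not isolated)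
Conditions: LiN(i-Pr)2, THF, −78 °C; CH2=NMe2+ I−, −78 °C → rt; then MeI, MeOH, rt; then aq. NaHCO3, CH2Cl2
Reagents that add atoms: Eschenmoser's salt (N,N-dimethylmethyleneiminium iodide), C=[N+](C)C.[I-]
Why: Mannich reaction of the lactone lithium enolate with the iminium salt, quaternisation and E1cB elimination of trimethylamine give the exocyclic C11=C13 alkene; the C11 configuration is lost again and C7 is not enolisable.

Step 15
Reactants: 23 α-methylene lactone
Product: 24 C9 alcohol (C8 OTBS kept)
Conditions: PPTS, MeOH/CH2Cl2, 0 °C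
Reagents that add atoms: none
Why: acid-catalysed methanolysis removes the triethylsilyl ether much faster than the bulkier tert-butyldimethylsilyl ether (selective desilylation).

Step 16
Reactants: 24 C9 alcohol
Product: 25 C9 acetate
Conditions: Ac2O, pyridine, DMAP (cat.), CH2Cl2, 0 °C → rt
Reagents that add atoms: acetic anhydride, CC(=O)OC(C)=O
Why: DMAP-catalysed acylation of the secondary allylic alcohol with retention at C9.

Step 17
Reactants: 25 C9 acetate
Product: 26 C8 alcohol
Conditions: HF·pyridine, pyridine, THF, 0 °C → rt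
Reagents that add atoms: none
Why: fluoride-driven cleavage of the silyl ether under buffered acidic conditions, which should not move the neighbouring acetate or open the lactone.

Step 18
Reactants: 27 (S)-2-hydroxy-2-methylbutanoic acid
Product: 28 (S)-2-acetoxy-2-methylbutanoic acid
Conditions: AcCl, neat, 0 → 50 °C; then H2O
Reagents that add atoms: acetyl chloride, CC(Cl)=O
Why: O-acetylation of the tertiary α-hydroxy acid with an acid chloride; the quaternary stereocentre has no hydrogen and cannot epimerise.

Step 19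
Reactants: 28 (S)-2-acetoxy-2-methylbutanoic acid
Product: 29 (S)-2-acetoxy-2-methylbutanoyl chloride
Conditions: (COCl)2, DMF (cat.), CH2Cl2, 0 °C → rt
Reagents that add atoms: oxalyl chloride, O=C(Cl)C(Cl)=O
Why: acid chloride formation through the Vilsmeier-type chloroiminium catalyst; the chloride is used crude.

Step 20
Reactants: 26 C8 alcohol; 29 (S)-2-acetoxy-2-methylbutanoyl chloride
Product: 30 C8 (S)-2-acetoxy-2-methylbutanoate
Conditions: DMAP, Et3N, CH2Cl2, 0 → 40 °C
Reagents that add atoms: none
Why: DMAP-catalysed acyl transfer from the acid chloride to the secondary alcohol, with retention at C8 and at the side-chain centre.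

Step 21
Reactants: 30 diester PMB ether
Product: 31 C14 allylic alcohol
Conditions: DDQ, CH2Cl2/pH 7 buffer, 0 °C
Reagents that add atoms: none
Why: oxidative cleavage of the p-methoxybenzyl ether by DDQ leaves the esters, the alkenes and the α-methylene lactone alone.

Step 22
Reactants: 31 C14 allylic alcohol
Product: 32 CNP0499875.1 (target)
Conditions: MnO2, CH2Cl2, rt
Reagents that add atoms: none
Why: MnO2 oxidises the primary allylic alcohol to the C14 enal under neutral conditions, so the base-sensitive 2-formyl allylic acetate array appears only in the last step.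

**Compound list**
1 | neryl acetate, (Z)-3,7-dimethylocta-2,6-dien-1-yl acetate | CC(C)=CCC/C(C)=C\COC(C)=O | starting material
2 | 6,7-epoxyneryl acetate (racemic epoxide) | CC1(C)OC1CC/C(C)=C\COC(C)=O | intermediate
3 | (Z)-3-methyl-6-oxohex-2-en-1-yl acetate | O=CCC/C(C)=C\COC(C)=O | intermediate
4 | dimethyl malonate | COC(=O)CC(=O)OC | starting material
5 | dimethyl 2-[(Z)-6-acetoxy-4-methylhex-4-en-1-ylidene]malonate | COC(=O)C(=CCC/C(C)=C\COC(C)=O)C(=O)OC | intermediate
6 | (Z)-2-(6-hydroxy-4-methylhex-4-en-1-ylidene)propane-1,3-diol | OCC(CO)=CCC/C(C)=C\CO | intermediate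
7 | (Z)-6-(2,2-dimethyl-1,3-dioxan-5-ylidene)-3-methylhex-2-en-1-ol | CC1(C)OCC(=CCC/C(C)=C\CO)CO1 | intermediate
8 | (Z)-6-(2,2-dimethyl-1,3-dioxan-5-ylidene)-3-methylhex-2-enal | CC1(C)OCC(=CCC/C(C)=C\C=O)CO1 | intermediate
9 | (S)-4-benzyl-2-oxazolidinone | O=C1N[C@@H](Cc2ccccc2)CO1 | starting material
10 | methyl 4-chloro-4-oxobutanoate | COC(=O)CCC(Cl)=O | starting material
11 | methyl 4-[(S)-4-benzyl-2-oxooxazolidin-3-yl]-4-oxobutanoate | COC(=O)CCC(=O)N1[C@@H](Cc2ccccc2)COC1=O | intermediate
12 | (Z)-O-dibutylboryl enolate of 11 | CCCCB(CCCC)O/C(=C\CC(=O)OC)N1[C@@H](Cc2ccccc2)COC1=O | intermediate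
13 | methyl (3S,4R,5Z)-3-[(S)-4-benzyl-2-oxooxazolidine-3-carbonyl]-9-(2,2-dimethyl-1,3-dioxan-5-ylidene)-4-hydroxy-6-methylnon-5-enoate (6R,7S in ring numbering) | COC(=O)C[C@H](C(=O)N1[C@@H](Cc2ccccc2)COC1=O)[C@H](O)/C=C(/C)CCC=C1COC(C)(C)OC1 | intermediate
14 | (S)-4-benzyl-3-{(2R,3S)-2-[(1Z)-7-hydroxy-6-(hydroxymethyl)-2-methylhepta-1,5-dien-1-yl]-5-oxotetrahydrofuran-3-carbonyl}oxazolidin-2-one (trans-lactone, 6R,7S) | O=C1C[C@H](C(=O)N2[C@@H](Cc3ccccc3)COC2=O)[C@@H](/C=C(/C)CCC=C(CO)CO)O1 | intermediate
15 | mono-PMB ether of 14: C14 OPMB, C9 OH (both C1=C10 isomers; C9 trans to C2 drawn) | O=C1C[C@H](C(=O)N2[C@@H](Cc3ccccc3)COC2=O)[C@@H](/C=C(/C)CC/C=C(/CO)COCc4ccc(OC)cc4)O1 | intermediate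
16 | trans-lactone diol: C8 and C9 primary alcohols, C14 OPMB (same spatial arrangement at C6 and C7 as 14; both C1=C10 isomers, C9 trans to C2 drawn) | O=C1C[C@H](CO)[C@@H](/C=C(/C)CC/C=C(/CO)COCc2ccc(OC)cc2)O1 | intermediate
17 | seco-dialdehyde (6R,7S): C9 enal, C8 aldehyde on the trans-lactone, C14 OPMB (both C1=C10 isomers, E drawn) | O=C1C[C@H](C=O)[C@@H](/C=C(/C)CC/C=C(/C=O)COCc2ccc(OC)cc2)O1 | intermediate
18 | (E)-γ-triethylsilyloxyallylchromium dichloride from 17 (trivalent chromium on C1; C1 configuration not fixed) | CC[Si](CC)(CC)O/C=C(\COCc1ccc(OC)cc1)C(CC/C(C)=C\[C@H]1OC(=O)C[C@@H]1C=O)[Cr](Cl)Cl | intermediate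
19 | ten-membered 6,12-lactone: C8 OH, C9 OSiEt3, C14 OPMB, 1(10)-ring-cis, 4Z; C6–C9 arranged as in the target (8S,9R) | C1C(=O)O[C@@H]2/C=C(/C)CC/C=C(/COCc3ccc(OC)cc3)[C@@H](O[Si](CC)(CC)CC)[C@@H](O)[C@@H]12 | intermediate
20 | C8 tert-butyldimethylsilyl ether of 19 | C1C(=O)O[C@@H]2/C=C(/C)CC/C=C(/COCc3ccc(OC)cc3)[C@@H](O[Si](CC)(CC)CC)[C@@H](O[Si](C)(C)C(C)(C)C)[C@@H]12 | intermediate
21 | C11 dimethylaminomethyl lactone (Mannich base, C11 epimers) | CN(C)CC1C(=O)O[C@@H]2/C=C(/C)CC/C=C(/COCc3ccc(OC)cc3)[C@@H](O[Si](CC)(CC)CC)[C@@H](O[Si](C)(C)C(C)(C)C)[C@@H]12 | intermediate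
22 | trimethylammonium iodide of 21 | C[N+](C)(C)CC1C(=O)O[C@@H]2/C=C(/C)CC/C=C(/COCc3ccc(OC)cc3)[C@@H](O[Si](CC)(CC)CC)[C@@H](O[Si](C)(C)C(C)(C)C)[C@@H]12.[I-] | intermediate
23 | α-methylene lactone: C8 OTBS, C9 OSiEt3, C14 OPMB | C=C1C(=O)O[C@@H]2/C=C(/C)CC/C=C(/COCc3ccc(OC)cc3)[C@@H](O[Si](CC)(CC)CC)[C@@H](O[Si](C)(C)C(C)(C)C)[C@@H]12 | intermediate
24 | α-methylene lactone: C8 OTBS, C9 OH | C=C1C(=O)O[C@@H]2/C=C(/C)CC/C=C(/COCc3ccc(OC)cc3)[C@@H](O)[C@@H](O[Si](C)(C)C(C)(C)C)[C@@H]12 | intermediate
25 | α-methylene lactone: C8 OTBS, C9 OAc | C=C1C(=O)O[C@@H]2/C=C(/C)CC/C=C(/COCc3ccc(OC)cc3)[C@@H](OC(C)=O)[C@@H](O[Si](C)(C)C(C)(C)C)[C@@H]12 | intermediate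
26 | α-methylene lactone: C8 OH, C9 OAc | C=C1C(=O)O[C@@H]2/C=C(/C)CC/C=C(/COCc3ccc(OC)cc3)[C@@H](OC(C)=O)[C@@H](O)[C@@H]12 | intermediate
27 | (S)-2-hydroxy-2-methylbutanoic acid | CC[C@](C)(O)C(=O)O | starting material
28 | (S)-2-acetoxy-2-methylbutanoic acid | CC[C@](C)(OC(C)=O)C(=O)O | intermediate
29 | (S)-2-acetoxy-2-methylbutanoyl chloride | CC[C@](C)(OC(C)=O)C(Cl)=O | intermediate
30 | C8 (S)-2-acetoxy-2-methylbutanoate, C9 acetate, C14 OPMB | C=C1C(=O)O[C@@H]2/C=C(/C)CC/C=C(/COCc3ccc(OC)cc3)[C@@H](OC(C)=O)[C@@H](OC(=O)[C@](C)(CC)OC(C)=O)[C@@H]12 | intermediate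
31 | C14 allylic alcohol | C=C1C(=O)O[C@@H]2/C=C(/C)CC/C=C(/CO)[C@@H](OC(C)=O)[C@@H](OC(=O)[C@](C)(CC)OC(C)=O)[C@@H]12 | intermediate
32 | CNP0499875.1 (6R,7S,8S,9R; side chain 2S; 14-al) | C=C1C(=O)O[C@@H]2/C=C(/C)CC/C=C(/C=O)[C@@H](OC(C)=O)[C@@H](OC(=O)[C@](C)(CC)OC(C)=O)[C@@H]12 | target

**Step count**
Total: 22 steps. Longest linear sequence: 19 steps (steps 1–5, 7–17, 20–22).

**Steps most likely to fail**

Step 12 (the new chromium cyclisation). The allylchromium may add to a second molecule instead of closing the ring, may be protonated before it reacts, or may attack the C8 aldehyde without face selectivity relative to C7. The fallback sets out from 17 and uses a known low-valent titanium pinacol macrocyclisation of the dialdehyde (TiCl3(DME)1.5, Zn–Cu, DME, 25 °C, syringe-pump addition). This should give the ten-membered 8,9-diol F1 as a mixture of diol stereoisomers, from which the 8S,9R isomer is separated. Monosilylation of its allylic C9 hydroxyl, the less hindered of the two (Et3SiOTf 1 equiv, 2,6-lutidine, CH2Cl2, −78 °C), comes back to the route at 19.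

Step 20 (acylation at C8). Acyl transfer to the hindered C8 hydroxyl may be so slow that the neighbouring C9 acetate migrates to C8 or the acid chloride is consumed otherwise. The fallback sets out from 19 and 27 and inverts the order of the two acylations. Acid 27 is silylated twice (Et3SiCl, imidazole, DMF) to triethylsilyl (S)-2-methyl-2-(triethylsilyloxy)butanoate F2, and (COCl)2 with DMF (cat.) turns this into (S)-2-methyl-2-(triethylsilyloxy)butanoyl chloride F3, which has no enolisable hydrogen. Acylation of the free C8 hydroxyl of 19 (DMAP, Et3N, CH2Cl2) gives the C8 ester F4 while C9 still carries its silyl ether. Methylenation as in step 14 then gives, through the Mannich base F5 and its methiodide F6, the α-methylene lactone F7. HF·pyridine removes both triethylsilyl groups to give the diol F8, and acetylation of the C9 and the tertiary side-chain hydroxyls (Ac2O, DMAP, Et3N, CH2Cl2, 40 °C) comes back to the route at 30.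

Step 10 (hydride removal of the auxiliary). Under the basic borohydride conditions the freed C8 alkoxide may attack the lactone carbonyl (translactonisation to the 8,12-lactone), or the lactone oxygen may be eliminated from C6 after deprotonation at C7. The fallback sets out from 15 and never frees a C8 alcohol. Thiolate cleavage of the imide (EtSH, n-BuLi, THF, 0 °C) gives the S-ethyl thioester F9. Fukuyama reduction (Et3SiH, Pd/C, acetone, rt) gives the C8 aldehyde F10 with the C9 alcohol still free. MnO2 (CH2Cl2, rt) then oxidises only the allylic C9 alcohol and comes back to the route at 17.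

Further compounds
F1 | step 12 | ten-membered 8,9-diol (8S,9R isomer), C14 OPMB | C1C(=O)O[C@@H]2/C=C(/C)CC/C=C(/COCc3ccc(OC)cc3)[C@@H](O)[C@@H](O)[C@@H]12
F2 | step 20 | triethylsilyl (S)-2-methyl-2-(triethylsilyloxy)butanoate | CC[C@](C)(O[Si](CC)(CC)CC)C(=O)O[Si](CC)(CC)CC
F3 | step 20 | (S)-2-methyl-2-(triethylsilyloxy)butanoyl chloride | CC[C@](C)(O[Si](CC)(CC)CC)C(Cl)=O
F4 | step 20 | C8 (S)-2-methyl-2-(triethylsilyloxy)butanoate of 19 | C1C(=O)O[C@@H]2/C=C(/C)CC/C=C(/COCc3ccc(OC)cc3)[C@@H](O[Si](CC)(CC)CC)[C@@H](OC(=O)[C@](C)(CC)O[Si](CC)(CC)CC)[C@@H]12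
F5 | step 20 | C11 dimethylaminomethyl derivative of F4 (C11 epimers) | CN(C)CC1C(=O)O[C@@H]2/C=C(/C)CC/C=C(/COCc3ccc(OC)cc3)[C@@H](O[Si](CC)(CC)CC)[C@@H](OC(=O)[C@](C)(CC)O[Si](CC)(CC)CC)[C@@H]12
F6 | step 20 | trimethylammonium iodide of F5 | C[N+](C)(C)CC1C(=O)O[C@@H]2/C=C(/C)CC/C=C(/COCc3ccc(OC)cc3)[C@@H](O[Si](CC)(CC)CC)[C@@H](OC(=O)[C@](C)(CC)O[Si](CC)(CC)CC)[C@@H]12.[I-]
F7 | step 20 | α-methylene lactone with C9 OSiEt3 and silylated C8 side chain | C=C1C(=O)O[C@@H]2/C=C(/C)CC/C=C(/COCc3ccc(OC)cc3)[C@@H](O[Si](CC)(CC)CC)[C@@H](OC(=O)[C@](C)(CC)O[Si](CC)(CC)CC)[C@@H]12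
F8 | step 20 | α-methylene lactone diol: C9 OH, C8 (S)-2-hydroxy-2-methylbutanoate | C=C1C(=O)O[C@@H]2/C=C(/C)CC/C=C(/COCc3ccc(OC)cc3)[C@@H](O)[C@@H](OC(=O)[C@](C)(CC)O)[C@@H]12
F9 | step 10 | S-ethyl thioester at C8 (trans-lactone, C9 OH, C14 OPMB) | O=C1C[C@H](C(=O)SCC)[C@@H](/C=C(/C)CC/C=C(/CO)COCc2ccc(OC)cc2)O1
F10 | step 10 | C8 aldehyde with free C9 alcohol | O=C1C[C@H](C=O)[C@@H](/C=C(/C)CC/C=C(/CO)COCc2ccc(OC)cc2)O1
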